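**Strategy.** The six-membered ring of the carane unit (bicyclo[4.1.0]heptane locants: C1/C6 cyclopropane CH, C7 CMe2, C2 the methine shared with the cyclopentane, C3 the ether carbon) is closed between C1 and C2. (+)-2-Carene supplies C1 and C3–C7 unchanged; ozonolysis turns its own C2 into a carboxyl group, and a decarboxylative 6-exo radical cyclisation of the derived N-acyloxyphthalimide onto an ene-dione makes the former methyl carbon the new C2. The step exploits the cis-1,2-disubstituted gem-dimethylcyclopropane: the inverting cyclopropyl radical can only give the cis-fused bicyclic ketone, which then templates the cyclopentane, a bridged lactone and the benzoxepine.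

Key step: step 4

Assumption: the carbon α to the ester (later lactone) carbonyl is formed as an epimer mixture in step 4 and is left undefined in the SMILES of 10–17; both epimers give the same enolate in step 10. Ring locants in names are those of the overview.

**Step 1**
Reactants: 1 (+)-2-carene
Product: 3 (1S,3R)-2,2-dimethyl-3-(3-oxobutyl)cyclopropane-1-carboxylic acid, via keto aldehyde 2 (not isolated)
Conditions: O3, CH2Cl2/MeOH, −78 °C; Me2S, −78 → 23 °C; then NaClO2, H2O2, NaH2PO4, MeCN/H2O, 0 → 23 °C
Reagents that add atoms: ozone, [O-][O+]=O; sodium chlorite, [Na+].[O-]Cl=O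
Why: Ozonolysis of the trisubstituted alkene followed by chlorite (Pinnick-type) oxidation of the aldehyde leaves both cyclopropane centres untouched, and any epimerisation next to the carboxyl group is harmless because that carbon becomes a radical in step 4.

**Step 2**
Reactants: 3 keto acid; 4 ethyl pyruvate
Product: 6 (E)-ene-dione acid, via aldol adduct 5 (not isolated)
Conditions: LiN(i-Pr)2 (2.2 equiv), THF, −78 °C; 4, −78 °C; aq. HCl; then p-TsOH·H2O (10 mol %), toluene, 80 °C
Reagents that add atoms: none
Why: The kinetic methyl-side lithium enolate of the carboxylate dianion adds to the very electrophilic ketone of the pyruvate (crossed aldol addition), and acid-catalysed dehydration through the ketone enol gives the conjugated, thermodynamically preferred E alkene.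

**Step 3**
Reactants: 6 ene-dione acid
Product: 7 N-acyloxyphthalimide (redox-active ester) of 6
Conditions: N-hydroxyphthalimide, DIC, DMAP (10 mol %), CH2Cl2, 0 → 23 °C
Reagents that add atoms: N-hydroxyphthalimide, ON1C(=O)c2ccccc2C1=O
Why: Carbodiimide (Steglich-type) esterification activates the hindered cyclopropanecarboxylic acid for single-electron reduction without touching the ene-dione.

**Step 4**
Reactants: 7 redox-active ester
Product: 10 ethyl 2-(7,7-dimethyl-3-oxobicyclo[4.1.0]heptan-2-yl)propanoate, via cyclopropyl radical 8 (not isolated), via α-ester radical 9 (not isolated)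
Conditions: Ru(bpy)3(PF6)2 (2 mol %), Hantzsch ester (1.5 equiv), CH2Cl2 (0.01 M), blue LEDs, 23 °C
Reagents that add atoms: none
Why: Single-electron reduction of the N-acyloxyphthalimide (photoreduced ruthenium complex, Hantzsch ester as terminal reductant) expels phthalimide anion and CO2 to give the cyclopropyl σ-radical 8, which adds to the unsubstituted alkene carbon of the ene-dione to give the tertiary α-ester radical 9, quenched by hydrogen-atom transfer from the Hantzsch ester; the closest known reaction type is the reductive decarboxylative Giese addition of redox-active esters, here run intramolecularly. The six-membered ring is closed in the 6-exo-trig mode, in preference to 7-endo attack on the methyl-bearing alkene carbon, which is equally polarity-matched but slower and more hindered. The two cyclopropane centres C1 and C6 can only end cis-fused, because the cyclopropyl radical inverts freely and a trans-bicyclo[4.1.0]heptane is prohibitively strained, so the C6 configuration taken from 2-carene fixes both. The new methine C2 should place its side chain anti to the CMe2 bridge in the transition state and, being α to the ketone, is in any case equilibrated to that isomer in step 5; the centre α to the ester is not controlled and is corrected in step 10. The step needs cyclisation to outrun hydrogen capture by the very reactive cyclopropyl radical and reduction of the acceptor, which high dilution, only a modest excess of the hydrogen donor and the doubly activated alkene should secure.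

**Step 5**
Reactants: 10 bicyclic keto ester
Product: 11 ethyl 2-(7,7-dimethyl-4-methylidene-3-oxobicyclo[4.1.0]heptan-2-yl)propanoate
Conditions: (CH2O)n, N-methylanilinium trifluoroacetate, THF, 65 °C
Reagents that add atoms: paraformaldehyde (formaldehyde), C=O
Why: Mannich-type α-methylenation can only finish at C4, the one α-carbon with two hydrogens, and the mildly acidic medium also equilibrates C2 to the epimer with the side chain anti to the CMe2 bridge.

**Step 6**
Reactants: 11 α-methylene ketone
Product: 12 ethyl 2-(4,7,7-trimethyl-3-oxobicyclo[4.1.0]heptan-2-yl)propanoate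
Conditions: H2 (1 atm), Pd/C (10 wt %), EtOAc, 23 °C
Reagents that add atoms: none
Why: Heterogeneous hydrogenation of the exocyclic enone alkene delivers hydrogen to the convex face anti to the CMe2 bridge (as in the hydrogenation of 3-carene to cis-carane), so the new C4 methyl ends syn to the cyclopropane.

**Step 7**
Reactants: 12 methyl ketone
Product: 14 trans-fused vinyl γ-lactone, via hydroxy ester alkoxide 13 (not isolated)
Conditions: CeCl3, CH2=CHMgBr, THF, −78 → 23 °C; aq. NH4Cl
Reagents that add atoms: vinylmagnesium bromide, C=C[Mg]Br
Why: The non-basic organocerium reagent adds 1,2 to the hindered ketone from the face anti to the CMe2 bridge (the carane ring is bent away from that bridge), setting the quaternary C3 with oxygen syn to the cyclopropane, and the alkoxide closes onto the γ-ester on warming to give the trans-fused lactone.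

**Step 8**
Reactants: 14 vinyl lactone
Product: 16 2-hydroxyethyl lactone, via B-alkyl-9-BBN adduct 15 (not isolated)
Conditions: 9-BBN, THF, 0 → 23 °C; then H2O2 (30 %), aq. NaOAc, 0 °C
Reagents that add atoms: hydrogen peroxide, OO
Why: Anti-Markovnikov hydroboration of the monosubstituted alkene with a bulky borane and buffered oxidation give the primary alcohol while lactone and cyclopropane stay intact.

**Step 9**
Reactants: 16 hydroxyethyl lactone
Product: 17 2-iodoethyl lactone
Conditions: I2, PPh3, imidazole, CH2Cl2, 0 → 23 °C
Reagents that add atoms: iodine, II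
Why: Appel-type iodination of the unhindered primary alcohol proceeds by SN2 under neutral conditions.

**Step 10**
Reactants: 17 iodoethyl lactone
Product: 18 bridged lactone (2-oxabicyclo[2.2.1]heptan-3-one fused to the carane)
Conditions: LiN(i-Pr)2, THF/DMPU, −78 → 0 °C
Reagents that add atoms: none
Why: The lactone enolate (the only acidic C–H, so both epimers converge) is alkylated 5-exo-tet by the iodoethyl arm, which can only reach it from the lactone face on which it sits, so the methyl-bearing quaternary carbon is formed with the configuration enforced by the new ethano bridge (intramolecular enolate alkylation).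

**Step 11**
Reactants: 18 bridged lactone; 19 1-fluoro-3,5-dimethoxybenzene
Product: 22 bridged benzoxepinone, via aryllithium 20 (not isolated), via fluoro keto alkoxide 21 (not isolated)
Conditions: 19, n-BuLi, THF, −78 °C; 18, −78 °C; then DMPU, 23 → 60 °C
Reagents that add atoms: none
Why: Lithiation of 19 between F and OMe gives an aryl-lithium that opens the strained, non-enolisable lactone to a hindered aryl ketone and a tertiary alkoxide, and the alkoxide then displaces the fluoride ortho to the ketone (intramolecular SNAr) to close the seven-membered aryl ether ring.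

**Step 12**
Reactants: 22 benzoxepinone
Product: 23 benzylic alcohol (epimer mixture at the carbinol carbon)
Conditions: LiAlH4, THF, 0 → 40 °C
Reagents that add atoms: none
Why: Hydride reduction of the hindered aryl ketone gives the benzylic alcohol, whose configuration is irrelevant because step 13 passes through the cation.

**Step 13**
Reactants: 23 benzylic alcohol
Product: 24 methallyl compound
Conditions: methallyltrimethylsilane, BF3·OEt2 (0.5 equiv), CH2Cl2, −78 → −20 °C
Reagents that add atoms: methallyltrimethylsilane, CC(=C)C[Si](C)(C)C
Why: The Lewis acid ionises the alcohol to a benzylic cation stabilised by three ortho/para oxygens and lacking β-hydrogens, and Hosomi–Sakurai-type capture by the allylsilane should occur from the face syn to the one-carbon bridge (whose inward substituent is only H) rather than the more shielded ethano-bridge face, which sets the benzylic centre.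

**Step 14**
Reactants: 24 methallyl compound
Product: 25 isobutyl compound
Conditions: H2 (1 atm), Pd/C (10 wt %), EtOAc, 23 °C
Reagents that add atoms: none
Why: Hydrogenation of the unhindered 1,1-disubstituted alkene is far faster than any reaction of the remote, unactivated cyclopropane.

**Step 15**
Reactants: 25 isobutyl compound
Product: 26 di-O-methyl ether of the target
Conditions: Cl2CHOMe, TiCl4, CH2Cl2, −78 → 0 °C; then H2O
Reagents that add atoms: dichloromethyl methyl ether, COC(Cl)Cl; water, O
Why: Rieche formylation attacks the only two free positions of the tri-oxygenated arene, each ortho/para to alkoxy groups, and hydrolysis of the chloro ethers gives the dialdehyde.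

**Step 16**
Reactants: 26 dialdehyde dimethyl ether
Product: 27 CNP0202714.1
Conditions: NaSEt, DMF, 110 °C; then aq. HCl
Reagents that add atoms: none
Why: Thiolate SN2 demethylation cleaves the two methyl ethers, both activated by ortho/para formyl groups, and cannot attack the tertiary alkyl aryl ether or the cyclopropane.

**Compound list**
1 | (+)-2-carene, (1S,6R)-3,7,7-trimethylbicyclo[4.1.0]hept-2-ene | CC1=C[C@H]2[C@@H](CC1)C2(C)C | starting material
2 | (1S,3R)-2,2-dimethyl-3-(3-oxobutyl)cyclopropane-1-carbaldehyde | O=C[C@H]1[C@@H](CCC(C)=O)C1(C)C | intermediate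
3 | (1S,3R)-2,2-dimethyl-3-(3-oxobutyl)cyclopropane-1-carboxylic acid | OC(=O)[C@H]1[C@@H](CCC(C)=O)C1(C)C | intermediate
4 | ethyl pyruvate | CCOC(=O)C(C)=O | starting material
5 | cis-3-(6-ethoxy-5-hydroxy-5-methyl-3,6-dioxohexyl)-2,2-dimethylcyclopropane-1-carboxylic acid (carbinol epimers) | OC(=O)[C@H]1[C@@H](CCC(=O)CC(C)(O)C(=O)OCC)C1(C)C | intermediate
6 | cis-3-[(E)-6-ethoxy-5-methyl-3,6-dioxohex-4-enyl]-2,2-dimethylcyclopropane-1-carboxylic acid | OC(=O)[C@H]1[C@@H](CCC(=O)/C=C(\C)C(=O)OCC)C1(C)C | intermediate
7 | 1,3-dioxoisoindolin-2-yl ester of 6 | O=C(ON1C(=O)c2ccccc2C1=O)[C@H]1[C@@H](CCC(=O)/C=C(\C)C(=O)OCC)C1(C)C | intermediate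
8 | 3,3-dimethyl-2-alkylcyclopropyl radical from 7 | CCOC(=O)/C(C)=C/C(=O)CC[C@@H]1[CH]C1(C)C | intermediate
9 | cyclised tertiary α-ester radical | CCOC(=O)[C](C)[C@@H]1C(=O)CC[C@@H]2[C@H]1C2(C)C | intermediate
10 | ethyl 2-(7,7-dimethyl-3-oxobicyclo[4.1.0]heptan-2-yl)propanoate; cis ring fusion, side chain anti to the CMe2 bridge, propanoate C2 epimers | CCOC(=O)C(C)[C@@H]1C(=O)CC[C@@H]2[C@H]1C2(C)C | intermediate
11 | ethyl 2-(7,7-dimethyl-4-methylidene-3-oxobicyclo[4.1.0]heptan-2-yl)propanoate | CCOC(=O)C(C)[C@@H]1C(=O)C(=C)C[C@@H]2[C@H]1C2(C)C | intermediate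
12 | ethyl 2-(4,7,7-trimethyl-3-oxobicyclo[4.1.0]heptan-2-yl)propanoate; 4-methyl syn to the CMe2 bridge, side chain anti | CCOC(=O)C(C)[C@@H]1C(=O)[C@@H](C)C[C@@H]2[C@H]1C2(C)C | intermediate
13 | ethyl 2-(3-hydroxy-4,7,7-trimethyl-3-vinylbicyclo[4.1.0]heptan-2-yl)propanoate, formed as its alkoxide (drawn as the alcohol); vinyl anti to the CMe2 bridge | CCOC(=O)C(C)[C@@H]1[C@](O)(C=C)[C@@H](C)C[C@@H]2[C@H]1C2(C)C | intermediate
14 | trans-fused γ-lactone between the C3 oxygen and the propanoate carbonyl of 13, vinyl on C3 | C=C[C@@]12OC(=O)C(C)[C@H]1[C@H]1[C@@H](C[C@@H]2C)C1(C)C | intermediate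
15 | B-(2-lactonylethyl)-9-borabicyclo[3.3.1]nonane | C1CC2CCCC(C1)B2CC[C@@]12OC(=O)C(C)[C@H]1[C@H]1[C@@H](C[C@@H]2C)C1(C)C | intermediate
16 | 2-hydroxyethyl analogue of lactone 14 | OCC[C@@]12OC(=O)C(C)[C@H]1[C@H]1[C@@H](C[C@@H]2C)C1(C)C | intermediate
17 | 2-iodoethyl analogue of lactone 14 | ICC[C@@]12OC(=O)C(C)[C@H]1[C@H]1[C@@H](C[C@@H]2C)C1(C)C | intermediate
18 | bridged lactone: 2-oxabicyclo[2.2.1]heptan-3-one whose C1–C7 bond is shared with the trimethylbicyclo[4.1.0]heptane, methyl on the bridgehead next to the carbonyl | O=C1O[C@]23CC[C@@]1(C)[C@H]2[C@H]1[C@@H](C[C@@H]3C)C1(C)C | intermediate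
19 | 1-fluoro-3,5-dimethoxybenzene | COc1cc(F)cc(OC)c1 | starting material
20 | 2-fluoro-4,6-dimethoxyphenyllithium | [Li]c1c(F)cc(OC)cc1OC | intermediate
21 | (2-fluoro-4,6-dimethoxyphenyl) ketone with the tertiary lithium alkoxide at the former lactone oxygen (drawn as the alcohol) | O[C@]12CC[C@](C)(C(=O)c3c(F)cc(OC)cc3OC)[C@H]1[C@H]1[C@@H](C[C@@H]2C)C1(C)C | intermediate
22 | bridged benzoxepinone: target skeleton with C=O at the benzylic carbon, OMe in place of both OH, no formyl groups | O=C1c2c(OC)cc(OC)cc2O[C@]23CC[C@@]1(C)[C@H]2[C@H]1[C@@H](C[C@@H]3C)C1(C)C | intermediate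
23 | benzylic alcohol from 22 (carbinol epimers) | OC1c2c(OC)cc(OC)cc2O[C@]23CC[C@@]1(C)[C@H]2[C@H]1[C@@H](C[C@@H]3C)C1(C)C | intermediate
24 | 2-methylallyl compound, benzylic substituent syn to the one-carbon bridge | C=C(C)C[C@H]1c2c(OC)cc(OC)cc2O[C@]23CC[C@@]1(C)[C@H]2[C@H]1[C@@H](C[C@@H]3C)C1(C)C | intermediate
25 | isobutyl compound (target lacking both formyl groups, as dimethyl ether) | CC(C)C[C@H]1c2c(OC)cc(OC)cc2O[C@]23CC[C@@]1(C)[C@H]2[C@H]1[C@@H](C[C@@H]3C)C1(C)C | intermediate
26 | di-O-methyl ether of the target | CC(C)C[C@H]1c2c(OC)c(C=O)c(OC)c(C=O)c2O[C@]23CC[C@@]1(C)[C@H]2[C@H]1[C@@H](C[C@@H]3C)C1(C)C | intermediate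
27 | CNP0202714.1 | CC(C)C[C@H]1c2c(O)c(C=O)c(O)c(C=O)c2O[C@]23CC[C@@]1(C)[C@H]2[C@H]1[C@@H](C[C@@H]3C)C1(C)C | target

Total step count: 16. Longest linear sequence: 16 steps (1 → 27); 4 and 19 are used as purchased.

**Steps most likely to fail**

Step 4. The cyclopropyl radical may capture a hydrogen atom before it cyclises, or the ene-dione may be reduced by single-electron transfer ahead of fragmentation of the ester. The fallback sets out from 6 and comes back at 10. Acid 6 is coupled with N-hydroxypyridine-2-thione (DCC, CH2Cl2, dark) to the thiohydroxamate ester F1. Irradiation of F1 alone (tungsten lamp, benzene, 0.005 M, no reductant and no hydrogen donor) should run a group-transfer chain in which the cyclised α-ester radical takes up the pyridylthio group, giving ethyl 2-(7,7-dimethyl-3-oxobicyclo[4.1.0]heptan-2-yl)-2-(pyridin-2-ylsulfanyl)propanoate F2. Bu3SnH/AIBN (benzene, 80 °C) then replaces the sulfur group by hydrogen to deliver 10.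

Step 11. The alkoxide may fail to displace fluoride because the ketone, flanked by two ortho substituents and a quaternary carbon, is twisted out of conjugation; the ortho-fluoro aryl-lithium may also lose LiF to an aryne on warming. The fallback sets out from 18 and comes back at 22. 1-Bromo-3,5-dimethoxybenzene is lithiated between Br and OMe (LiN(i-Pr)2, THF, −78 °C) to 2-bromo-4,6-dimethoxyphenyllithium F3, which opens 18 at −78 °C to the bromo hydroxy ketone F4. Intramolecular palladium-catalysed C–O coupling of the tertiary alcohol (Pd(OAc)2, 2-(di-tert-butylphosphino)-1,1′-binaphthyl, Cs2CO3, toluene, 80 °C) closes the same ether ring without any need for activation by the ketone and gives 22.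

Step 13. The allylsilane may enter from the ethano-bridge face, or with poor facial selectivity. The fallback sets out from 22 and comes back at 25; it inverts the order of C–C and C–H bond formation at the benzylic carbon. i-BuLi/CeCl3 (THF, −78 °C) adds to ketone 22 to give the tertiary benzylic alcohol F5, and ionic hydrogenation (Et3SiH, CF3CO2H, CH2Cl2, −40 °C) delivers hydride instead of carbon to the preferred face of the same kind of cation, giving the opposite benzylic configuration directly as 25.

**Further compounds**
F1 | step 4 | 2-thioxopyridin-1(2H)-yl ester of acid 6 | S=c1ccccn1OC(=O)[C@H]1[C@@H](CCC(=O)/C=C(\C)C(=O)OCC)C1(C)C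
F2 | step 4 | ethyl 2-(7,7-dimethyl-3-oxobicyclo[4.1.0]heptan-2-yl)-2-(pyridin-2-ylsulfanyl)propanoate | CCOC(=O)C(C)(Sc1ccccn1)[C@@H]1C(=O)CC[C@@H]2[C@H]1C2(C)C
F3 | step 11 | 2-bromo-4,6-dimethoxyphenyllithium | [Li]c1c(Br)cc(OC)cc1OC
F4 | step 11 | (2-bromo-4,6-dimethoxyphenyl) ketone with free tertiary alcohol (bromo analogue of 21) | O[C@]12CC[C@](C)(C(=O)c3c(Br)cc(OC)cc3OC)[C@H]1[C@H]1[C@@H](C[C@@H]2C)C1(C)C
F5 | step 13 | tertiary benzylic alcohol from isobutyl addition to 22 | CC(C)CC1(O)c2c(OC)cc(OC)cc2O[C@]23CC[C@@]1(C)[C@H]2[C@H]1[C@@H](C[C@@H]3C)C1(C)C
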